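The bond between the ketone carbon and the methyl-bearing α-carbon (C2 of the side chain) is cut last-but-two, after removal of three MOM ethers and a ketone → carbinol change of oxidation level; the cut is a lithiation–borylation (1,2-metallate shift) that divides the target into benzylic carbamate 22, carrying the whole 5-aryl-2,4-dioxygenated pyridine, and secondary boronic ester 13.
Enabling feature: the acyl carbon sits on C3 of the pyridine ring between the C2 and C4 oxygens. One oxidation level down it is an electron-rich, doubly flanked benzylic O-carbamate carbon that can be lithiated and can then expel the carbamate, so this normally electrophilic carbon is joined as a carbanion to the boron-bound (also donor) α-carbon, and the boron it receives becomes the ketone oxygen.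
13 is cut further at C2–C3 (sparteine-controlled homologation of primary boronic ester 9 with lithiated ethyl carbamate) and at C4–C5 (Evans alkylation with tiglyl bromide); 22 is cut at the aryl–pyridine bond (Suzuki) and at C3–CH2O (directed metalation).
Forward order: chain 1 → 13 (steps 1–6), pyridine 14 → 22 (steps 7–11; both rings are bought, none is built), union (step 12), oxidation (step 13), deprotection (step 14).
Stereochemistry: 6E from tiglyl alcohol; C4 (R) from the (R)-benzyloxazolidinone alkylation; C2 (S) from (+)-sparteine-directed lithiation of ethyl carbamate, carried through step 12 by a stereoretentive migration.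

Key step: step 12

Assumption: ethyl N,N-diisopropylcarbamate and (+)-sparteine are taken as purchasable (the carbamate is otherwise one step from ethanol and the carbamoyl chloride), and alkylation of the silver salt of the pyridone is taken to occur on both oxygens.

Step 1
Reactants: 1 (E)-2-methylbut-2-en-1-ol (tiglyl alcohol)
Product: 2 (E)-1-bromo-2-methylbut-2-ene
Conditions: PBr3 (0.4 equiv), Et2O, 0 °C
Reagents that add atoms: phosphorus tribromide, BrP(Br)Br
Why: Conversion of a primary allylic alcohol into the bromide by SN2 displacement of the bromophosphite should leave the E-trisubstituted alkene untouched at 0 °C.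

Step 2
Reactants: 3 (R)-4-benzyl-3-propanoyl-1,3-oxazolidin-2-one; 2 (E)-1-bromo-2-methylbut-2-ene
Product: 5 (R)-4-benzyl-3-[(2S,4E)-2,4-dimethylhex-4-enoyl]-1,3-oxazolidin-2-one, via sodium Z-enolate 4 (not isolated)
Conditions: NaHMDS, THF, −78 °C; then 2 (excess), −78 → −40 °C
Reagents that add atoms: none
Why: Evans asymmetric alkylation, in which the chelated sodium Z-enolate is alkylated by the reactive allylic bromide on the face away from the benzyl group, should set the methyl-bearing centre (C4 of the target) as 2S in the imide.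

Step 3
Reactants: 5 (R)-4-benzyl-3-[(2S,4E)-2,4-dimethylhex-4-enoyl]-1,3-oxazolidin-2-one
Product: 6 (2S,4E)-2,4-dimethylhex-4-en-1-ol
Conditions: LiBH4, EtOH (1 equiv), Et2O, 0 °C
Reagents that add atoms: none
Why: Reductive cleavage of the N-acyl oxazolidinone by hydride attack at the exocyclic carbonyl should give the primary alcohol without epimerisation and release the auxiliary, the isolated alkene being inert to borohydride.

Step 4
Reactants: 6 (2S,4E)-2,4-dimethylhex-4-en-1-ol
Product: 7 (2E,5S)-6-iodo-3,5-dimethylhex-2-ene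
Conditions: I2, PPh3, imidazole, CH2Cl2, 0 °C → rt
Reagents that add atoms: iodine, II
Why: Appel-type iodination of a primary alcohol proceeds by SN2 at the CH2 carbon, so the neighbouring stereocentre is not touched.

Step 5
Reactants: 7 (2E,5S)-6-iodo-3,5-dimethylhex-2-ene
Product: 9 2-[(2R,4E)-2,4-dimethylhex-4-en-1-yl]-4,4,5,5-tetramethyl-1,3,2-dioxaborolane, via alkyllithium 8 (not isolated)
Conditions: t-BuLi (2.1 equiv), Et2O, −78 °C; then i-PrOBpin, −78 °C → rt
Reagents that add atoms: 2-isopropoxy-4,4,5,5-tetramethyl-1,3,2-dioxaborolane, CC(C)OB1OC(C)(C)C(C)(C)O1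
Why: Iodine–lithium exchange of a primary iodide followed by electrophilic borylation is standard, and the resulting pent-4-enyl-type lithium has no favourable cyclisation mode at −78 °C.

Step 6
Reactants: 10 ethyl N,N-diisopropylcarbamate; 9 2-[(2R,4E)-2,4-dimethylhex-4-en-1-yl]-4,4,5,5-tetramethyl-1,3,2-dioxaborolane
Product: 13 2-[(2S,4R,6E)-4,6-dimethyloct-6-en-2-yl]-4,4,5,5-tetramethyl-1,3,2-dioxaborolane, via lithiated ethyl carbamate 11 (not isolated), via boronate complex 12 (not isolated)
Conditions: 10, s-BuLi, (+)-sparteine, Et2O, −78 °C, 5 h; then 9, −78 °C, 1 h; then MgBr2·OEt2, reflux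
Reagents that add atoms: none
Why: Hoppe–Aggarwal lithiation–borylation, in which (+)-sparteine directs removal of one enantiotopic proton to give the (R)-lithiated carbamate, borylation occurs with retention and the primary alkyl group migrates with inversion at the carbamate carbon, should set C2 as S under reagent control independently of the C4 centre.

Step 7
Reactants: 14 4-hydroxypyridin-2(1H)-one
Product: 15 2,4-bis(methoxymethoxy)pyridine
Conditions: Ag2CO3, MOMCl, toluene, 0 °C → rt, dark
Reagents that add atoms: chloromethyl methyl ether, COCCl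
Why: Silver-mediated alkylation of the ambident 2-pyridone is a known O-selective reaction type, and the hard oxocarbenium-like electrophile should alkylate both the 4-hydroxyl and the lactam oxygen.

Step 8
Reactants: 15 2,4-bis(methoxymethoxy)pyridine
Product: 16 5-bromo-2,4-bis(methoxymethoxy)pyridine
Conditions: NBS, MeCN, 0 °C → rt
Reagents that add atoms: N-bromosuccinimide, O=C1CCC(=O)N1Br
Why: Electrophilic aromatic bromination should go to C5, which is para to the C2 alkoxy group, ortho to the C4 alkoxy group and less hindered than C3 between the two ethers.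

Step 9
Reactants: 16 5-bromo-2,4-bis(methoxymethoxy)pyridine; 17 [4-(methoxymethoxy)phenyl]boronic acid
Product: 18 2,4-bis(methoxymethoxy)-5-[4-(methoxymethoxy)phenyl]pyridine
Conditions: Pd(dppf)Cl2 (cat.), K2CO3, 1,4-dioxane/H2O, 85 °C
Reagents that add atoms: none
Why: Suzuki–Miyaura coupling of a heteroaryl bromide with an arylboronic acid is reliable, and MOM ethers are stable to hot aqueous carbonate.

Step 10
Reactants: 18 2,4-bis(methoxymethoxy)-5-[4-(methoxymethoxy)phenyl]pyridine
Product: 21 {2,4-bis(methoxymethoxy)-5-[4-(methoxymethoxy)phenyl]pyridin-3-yl}methanol, via 3-lithiopyridine 19 (not isolated), via aldehyde 20 (not isolated)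
Conditions: n-BuLi, THF, −78 °C; DMF, −78 → 0 °C; then MeOH, NaBH4, 0 °C
Reagents that add atoms: N,N-dimethylformamide, CN(C)C=O
Why: Directed ortho-metalation should occur at C3, the only position flanked by two OMOM directing groups, and formylation with DMF followed by borohydride reduction of the aldehyde released on adding methanol gives the benzylic alcohol in one flask.

Step 11
Reactants: 21 {2,4-bis(methoxymethoxy)-5-[4-(methoxymethoxy)phenyl]pyridin-3-yl}methanol
Product: 22 {2,4-bis(methoxymethoxy)-5-[4-(methoxymethoxy)phenyl]pyridin-3-yl}methyl N,N-diisopropylcarbamate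
Conditions: i-Pr2NCOCl, Et3N, DMAP (cat.), CH2Cl2, reflux
Reagents that add atoms: N,N-diisopropylcarbamoyl chloride, CC(C)N(C(C)C)C(Cl)=O
Why: DMAP-catalysed O-carbamoylation of a primary benzylic alcohol gives the Hoppe-type carbamate that both directs α-lithiation and later serves as the leaving group.

Step 12
Reactants: 22 {2,4-bis(methoxymethoxy)-5-[4-(methoxymethoxy)phenyl]pyridin-3-yl}methyl N,N-diisopropylcarbamate; 13 2-[(2S,4R,6E)-4,6-dimethyloct-6-en-2-yl]-4,4,5,5-tetramethyl-1,3,2-dioxaborolane
Product: 26 (2S,4R,6E)-1-{2,4-bis(methoxymethoxy)-5-[4-(methoxymethoxy)phenyl]pyridin-3-yl}-2,4,6-trimethyloct-6-en-1-ol (both C1 epimers), via lithiated carbamate 23 (not isolated), via boronate complex 24 (not isolated), via benzylic boronic ester 25 (not isolated)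
Conditions: 22, s-BuLi (1.1 equiv), Et2O, −78 °C, 30 min; 13, −78 °C, 1 h; MgBr2 in MeOH, −78 °C → rt, 16 h; then 2 M NaOH, 30% H2O2, THF, 0 °C → rt
Reagents that add atoms: hydrogen peroxide, OO
Why: s-BuLi removes a proton from the benzylic OCH2 group of 22 (dipole-stabilised, chelated by the carbamate carbonyl and a flanking OMOM oxygen) to give carbenoid 23, which adds to the boron of 13 to give boronate 24; on warming, the secondary alkyl group migrates from boron to the benzylic carbon with loss of the carbamate (1,2-metallate rearrangement), which forms the bond between the future ketone carbon and C2, and the C–B bond of 25 is then oxidised with retention to the carbinol. The closest known reaction type is the lithiation–borylation of lithiated benzylic carbamates with secondary pinacol boronic esters followed by oxidation. No ring is closed. No stereocentre of consequence is created: the carbinol carbon forms as both epimers and is erased in step 13, while C2 migrates with retention of configuration and C4 is remote, so the 2S,4R pattern of 13 should be carried over unchanged. The step needs lithiation of the OCH2 group in preference to ring or phenyl lithiation, and carbon migration in preference to reversal of boronate formation; the first is secured by the complex-induced proximity effect of the carbamate with only a slight excess of base at −78 °C, the second by the electron-rich 2,4-dialkoxypyridin-3-yl group, which makes the benzylic carbamate a good leaving group, assisted by MgBr2/MeOH.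

Step 13
Reactants: 26 (2S,4R,6E)-1-{2,4-bis(methoxymethoxy)-5-[4-(methoxymethoxy)phenyl]pyridin-3-yl}-2,4,6-trimethyloct-6-en-1-ol
Product: 27 (2S,4R,6E)-1-{2,4-bis(methoxymethoxy)-5-[4-(methoxymethoxy)phenyl]pyridin-3-yl}-2,4,6-trimethyloct-6-en-1-one
Conditions: Dess–Martin periodinane, NaHCO3, CH2Cl2, 0 °C → rt
Reagents that add atoms: none
Why: Dess–Martin oxidation of the hindered benzylic alcohol under buffered, non-enolising conditions should give the ketone from both carbinol epimers without epimerising the α-centre or touching the alkene and the pyridine.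

Step 14
Reactants: 27 (2S,4R,6E)-1-{2,4-bis(methoxymethoxy)-5-[4-(methoxymethoxy)phenyl]pyridin-3-yl}-2,4,6-trimethyloct-6-en-1-one
Product: 28 4-hydroxy-5-(4-hydroxyphenyl)-3-[(2S,4R,6E)-2,4,6-trimethyloct-6-enoyl]pyridin-2(1H)-one
Conditions: HCl (ca. 1.25 M in MeOH), THF, 0 °C → rt
Reagents that add atoms: none
Why: Acid-catalysed acetal exchange should remove the three MOM groups (methanol traps each methoxymethyl cation), the 2-hydroxypyridine tautomerises to the 2-pyridone, and dilute acid at room temperature should neither enolise the hydrogen-bonded ketone nor add to the trisubstituted alkene.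

Compound list
1 | (E)-2-methylbut-2-en-1-ol (tiglyl alcohol) | C/C=C(\C)CO | starting material
2 | (E)-1-bromo-2-methylbut-2-ene | C/C=C(\C)CBr | intermediate
3 | (R)-4-benzyl-3-propanoyl-1,3-oxazolidin-2-one | CCC(=O)N1[C@H](Cc2ccccc2)COC1=O | starting material
4 | sodium Z-enolate of 3 (not isolated) | C/C=C(\[O-])N1[C@H](Cc2ccccc2)COC1=O.[Na+] | intermediate
5 | (R)-4-benzyl-3-[(2S,4E)-2,4-dimethylhex-4-enoyl]-1,3-oxazolidin-2-one | C/C=C(\C)C[C@H](C)C(=O)N1[C@H](Cc2ccccc2)COC1=O | intermediate
6 | (2S,4E)-2,4-dimethylhex-4-en-1-ol | C/C=C(\C)C[C@H](C)CO | intermediate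
7 | (2E,5S)-6-iodo-3,5-dimethylhex-2-ene | C/C=C(\C)C[C@H](C)CI | intermediate
8 | [(2R,4E)-2,4-dimethylhex-4-en-1-yl]lithium (not isolated) | C/C=C(\C)C[C@H](C)C[Li] | intermediate
9 | 2-[(2R,4E)-2,4-dimethylhex-4-en-1-yl]-4,4,5,5-tetramethyl-1,3,2-dioxaborolane | C/C=C(\C)C[C@H](C)CB1OC(C)(C)C(C)(C)O1 | intermediate
10 | ethyl N,N-diisopropylcarbamate | CCOC(=O)N(C(C)C)C(C)C | starting material
11 | (R)-1-lithioethyl N,N-diisopropylcarbamate, (+)-sparteine complex (not isolated) | C[C@@H]([Li])OC(=O)N(C(C)C)C(C)C | intermediate
12 | lithium boronate complex formed from 9 and 11 (not isolated) | C/C=C(\C)C[C@H](C)C[B-]1(OC(C)(C)C(C)(C)O1)[C@H](C)OC(=O)N(C(C)C)C(C)C.[Li+] | intermediate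
13 | 2-[(2S,4R,6E)-4,6-dimethyloct-6-en-2-yl]-4,4,5,5-tetramethyl-1,3,2-dioxaborolane | C/C=C(\C)C[C@H](C)C[C@H](C)B1OC(C)(C)C(C)(C)O1 | intermediate
14 | 4-hydroxypyridin-2(1H)-one | O=c1cc(O)cc[nH]1 | starting material
15 | 2,4-bis(methoxymethoxy)pyridine | COCOc1ccnc(OCOC)c1 | intermediate
16 | 5-bromo-2,4-bis(methoxymethoxy)pyridine | COCOc1cc(OCOC)ncc1Br | intermediate
17 | [4-(methoxymethoxy)phenyl]boronic acid | COCOc1ccc(cc1)B(O)O | starting material
18 | 2,4-bis(methoxymethoxy)-5-[4-(methoxymethoxy)phenyl]pyridine | COCOc1ccc(cc1)-c1cnc(OCOC)cc1OCOC | intermediate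
19 | 3-lithio derivative of 18 (not isolated) | [Li]c1c(OCOC)ncc(-c2ccc(OCOC)cc2)c1OCOC | intermediate
20 | 2,4-bis(methoxymethoxy)-5-[4-(methoxymethoxy)phenyl]pyridine-3-carbaldehyde (not isolated) | O=Cc1c(OCOC)ncc(-c2ccc(OCOC)cc2)c1OCOC | intermediate
21 | {2,4-bis(methoxymethoxy)-5-[4-(methoxymethoxy)phenyl]pyridin-3-yl}methanol | OCc1c(OCOC)ncc(-c2ccc(OCOC)cc2)c1OCOC | intermediate
22 | {2,4-bis(methoxymethoxy)-5-[4-(methoxymethoxy)phenyl]pyridin-3-yl}methyl N,N-diisopropylcarbamate | CC(C)N(C(C)C)C(=O)OCc1c(OCOC)ncc(-c2ccc(OCOC)cc2)c1OCOC | intermediate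
23 | α-lithiated carbamate from 22 (not isolated) | [Li]C(OC(=O)N(C(C)C)C(C)C)c1c(OCOC)ncc(-c2ccc(OCOC)cc2)c1OCOC | intermediate
24 | lithium boronate complex formed from 13 and 23 (not isolated) | C/C=C(\C)C[C@H](C)C[C@H](C)[B-]1(OC(C)(C)C(C)(C)O1)C(OC(=O)N(C(C)C)C(C)C)c1c(OCOC)ncc(-c2ccc(OCOC)cc2)c1OCOC.[Li+] | intermediate
25 | 2-[(2S,4R,6E)-1-{2,4-bis(methoxymethoxy)-5-[4-(methoxymethoxy)phenyl]pyridin-3-yl}-2,4,6-trimethyloct-6-en-1-yl]-4,4,5,5-tetramethyl-1,3,2-dioxaborolane, both C1 epimers (not isolated) | C/C=C(\C)C[C@H](C)C[C@H](C)C(B1OC(C)(C)C(C)(C)O1)c1c(OCOC)ncc(-c2ccc(OCOC)cc2)c1OCOC | intermediate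
26 | (2S,4R,6E)-1-{2,4-bis(methoxymethoxy)-5-[4-(methoxymethoxy)phenyl]pyridin-3-yl}-2,4,6-trimethyloct-6-en-1-ol, both C1 epimers | C/C=C(\C)C[C@H](C)C[C@H](C)C(O)c1c(OCOC)ncc(-c2ccc(OCOC)cc2)c1OCOC | intermediate
27 | (2S,4R,6E)-1-{2,4-bis(methoxymethoxy)-5-[4-(methoxymethoxy)phenyl]pyridin-3-yl}-2,4,6-trimethyloct-6-en-1-one | C/C=C(\C)C[C@H](C)C[C@H](C)C(=O)c1c(OCOC)ncc(-c2ccc(OCOC)cc2)c1OCOC | intermediate
28 | 4-hydroxy-5-(4-hydroxyphenyl)-3-[(2S,4R,6E)-2,4,6-trimethyloct-6-enoyl]pyridin-2(1H)-one | C/C=C(\C)C[C@H](C)C[C@H](C)C(=O)c1c(O)c(-c2ccc(O)cc2)c[nH]c1=O | target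

Total step count: 14 steps.
Longest linear sequence: 9 steps (steps 1–6, then 12–14); the pyridine branch is 5 steps (7–11) before the union.

Steps most likely to fail

Step 12 (key step). Boronate formation between the doubly ortho-substituted lithiated carbamate and the secondary boronic ester may be too slow, or may reverse before the 1,2-shift, and the base may lithiate the phenyl ring next to its OMOM group. The fallback sets out from 13 and 18 and comes back to the route at 26; it brings the carbinol carbon in as a small carbenoid, so the same bond is still made by a stereoretentive 1,2-shift. 13 is treated with dichloromethyllithium (CH2Cl2, n-BuLi, THF, −100 °C; ZnCl2, → rt; Matteson homologation) to give 2-[(2S,4R,6E)-1-chloro-2,4,6-trimethyloct-6-en-1-yl]-4,4,5,5-tetramethyl-1,3,2-dioxaborolane F1. Buffered oxidation of this compound (H2O2, pH 7 phosphate, THF, 0 °C) should give (2S,4R,6E)-2,4,6-trimethyloct-6-enal F2. 18 is lithiated at C3 as in step 10 (n-BuLi, THF, −78 °C) to 19, which is added to F2 at −78 °C to give 26, and the route continues with step 13.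

Step 6. Facial discrimination in the sparteine-mediated deprotonation may be incomplete, or the 1,2-migration of the unactivated carbamate boronate may be sluggish, either of which lowers the purity at C2. The fallback sets out from 7 and comes back at 13; it sets C2 by catalyst-controlled hydroboration. 7 is coupled with vinylmagnesium bromide (CuI cat., THF, −20 → 0 °C) to give (4R,6E)-4,6-dimethylocta-1,6-diene F3. Copper(I)-catalysed enantioselective Markovnikov hydroboration of its terminal alkene (B2pin2, MeOH, KOt-Bu, CuCl, chiral bisphosphine of the enantiomeric series that gives the 2S centre; the trisubstituted alkene should not insert) gives 13.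

Step 10. Lithiation may occur on the phenyl ring ortho to its OMOM group, or butyllithium may add across the C6=N bond, in competition with deprotonation at C3. The fallback sets out from 15 (and uses 17) and comes back at 22; it introduces the C3 carbon before the aryl group, when C3 is the only doubly activated site. 15 is lithiated (n-BuLi, THF, −78 °C) to 3-lithio-2,4-bis(methoxymethoxy)pyridine F4 and quenched with DMF to give 2,4-bis(methoxymethoxy)pyridine-3-carbaldehyde F5. NaBH4 in MeOH gives [2,4-bis(methoxymethoxy)pyridin-3-yl]methanol F6, and carbamoylation as in step 11 gives [2,4-bis(methoxymethoxy)pyridin-3-yl]methyl N,N-diisopropylcarbamate F7. NBS in MeCN, with C3 now blocked, can only brominate C5 and gives [5-bromo-2,4-bis(methoxymethoxy)pyridin-3-yl]methyl N,N-diisopropylcarbamate F8. Suzuki coupling of F8 with 17 under the conditions of step 9 gives 22.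

Further compounds
F1 | step 12 | 2-[(2S,4R,6E)-1-chloro-2,4,6-trimethyloct-6-en-1-yl]-4,4,5,5-tetramethyl-1,3,2-dioxaborolane (both C1 epimers) | C/C=C(\C)C[C@H](C)C[C@H](C)C(Cl)B1OC(C)(C)C(C)(C)O1
F2 | step 12 | (2S,4R,6E)-2,4,6-trimethyloct-6-enal | C/C=C(\C)C[C@H](C)C[C@H](C)C=O
F3 | step 6 | (4R,6E)-4,6-dimethylocta-1,6-diene | C/C=C(\C)C[C@H](C)CC=C
F4 | step 10 | 3-lithio-2,4-bis(methoxymethoxy)pyridine | [Li]c1c(OCOC)nccc1OCOC
F5 | step 10 | 2,4-bis(methoxymethoxy)pyridine-3-carbaldehyde | O=Cc1c(OCOC)nccc1OCOC
F6 | step 10 | [2,4-bis(methoxymethoxy)pyridin-3-yl]methanol | OCc1c(OCOC)nccc1OCOC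
F7 | step 10 | [2,4-bis(methoxymethoxy)pyridin-3-yl]methyl N,N-diisopropylcarbamate | CC(C)N(C(C)C)C(=O)OCc1c(OCOC)nccc1OCOC
F8 | step 10 | [5-bromo-2,4-bis(methoxymethoxy)pyridin-3-yl]methyl N,N-diisopropylcarbamate | CC(C)N(C(C)C)C(=O)OCc1c(OCOC)ncc(Br)c1OCOC
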